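**Retrosynthetic overview**
1. Ring C of the flavonol is a 4-pyranone: carbonyl carbon C4 lies between arene carbon C4a and alkene carbon C3, and ring oxygen O1 is a phenol oxygen bound to C2. C4 is therefore carbon monoxide inserted between C4a of a 2-iodophenol (ring A) and the terminal alkyne carbon (future C3) of a 5-ethynyl-2,3-dihydrobenzofuran, and O1–C2 closes ring C in the same operation.
2. The 3-hydroxyl is added once ring C exists (C3 lithiation, borylation, oxidation); one acid step then removes all MOM and silyl groups.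
3. The alkyne comes from a 5-bromo-trans-2,3-dihydrobenzofuran by Sonogashira coupling. Its dihydrofuran ring (C2–C3 bond, both stereocentres) is made by enantioselective dirhodium-carbenoid insertion into the benzylic C–H of an aryl benzyl ether, followed by C3 epimerisation (cis to trans) and ester reduction.
4. The diazo ester derives from 2,3-dihydroxybenzaldehyde (bromination, MOM on O3, benzylation of O2 with the vanillin-derived alcohol, one-carbon homologation); the iodophenol derives from phloroglucinol.
5. Ring order: the three benzene rings are bought; the dihydrofuran ring is formed first (step 10) and pyranone ring C last (step 17).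

Key step: step 17

Remark: the 2R sense of induction of Rh2(S-PTTL)4 in step 10 is assumed from simpler 2-(benzyloxy)phenyl diazoacetates; if this substrate showed the opposite sense, Rh2(R-PTTL)4 would be used in the same step.

**Route**

Step 1
Reactants: 1 vanillin
Product: 2 3-methoxy-4-(methoxymethoxy)benzaldehyde
Conditions: MOMCl, i-Pr2NEt, CH2Cl2, 0 °C → rt
Reagents that add atoms: chloromethyl methyl ether, COCCl
Why: O-alkylation of the phenol (MOM protection) gives a base-stable acetal that survives all basic and organometallic steps and is removed in the final acid step.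

Step 2
Reactants: 2 3-methoxy-4-(methoxymethoxy)benzaldehyde
Product: 3 [3-methoxy-4-(methoxymethoxy)phenyl]methanol
Conditions: NaBH4, MeOH, 0 °C
Reagents that add atoms: none
Why: Borohydride reduction of an aromatic aldehyde to the benzylic alcohol leaves the MOM acetal untouched.

Step 3
Reactants: 4 2,3-dihydroxybenzaldehyde
Product: 5 5-bromo-2,3-dihydroxybenzaldehyde
Conditions: Br2, NaOAc, AcOH, rt
Reagents that add atoms: bromine, BrBr
Why: Electrophilic aromatic bromination should go to C5, which is para to the 2-hydroxyl and meta to the formyl group.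

Step 4
Reactants: 5 5-bromo-2,3-dihydroxybenzaldehyde
Product: 6 5-bromo-2-hydroxy-3-(methoxymethoxy)benzaldehyde
Conditions: NaH (2.1 equiv), DMF, 0 °C; MOMCl (1.0 equiv), 0 °C → rt
Reagents that add atoms: chloromethyl methyl ether, COCCl
Why: In the dianion the 3-phenoxide is neither conjugated with nor chelated to the formyl group and is the more nucleophilic oxygen, so one equivalent of MOMCl should alkylate O3 and leave the 2-hydroxyl free (selective catechol-aldehyde monoalkylation).

Step 5
Reactants: 6 5-bromo-2-hydroxy-3-(methoxymethoxy)benzaldehyde; 3 [3-methoxy-4-(methoxymethoxy)phenyl]methanol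
Product: 7 5-bromo-2-{[3-methoxy-4-(methoxymethoxy)phenyl]methoxy}-3-(methoxymethoxy)benzaldehyde
Conditions: PPh3, DIAD, THF, 0 °C → rt
Reagents that add atoms: none
Why: Mitsunobu etherification of the acidic salicylaldehyde-type phenol with an activated primary benzylic alcohol runs under neutral conditions that spare both MOM acetals.

Step 6
Reactants: 7 5-bromo-2-{[3-methoxy-4-(methoxymethoxy)phenyl]methoxy}-3-(methoxymethoxy)benzaldehyde
Product: 8 racemic 1-(5-bromo-2-{[3-methoxy-4-(methoxymethoxy)phenyl]methoxy}-3-(methoxymethoxy)phenyl)-2,2,2-trichloroethanol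
Conditions: CHCl3 (excess), DBU (1 equiv), 0 °C → rt
Reagents that add atoms: chloroform, ClC(Cl)Cl
Why: Amidine-base-mediated addition of the trichloromethyl anion to a non-enolisable aromatic aldehyde gives the trichloromethyl carbinol, the first half of a Jocic-Reeve homologation.

Step 7
Reactants: 8 racemic trichloromethyl carbinol
Product: 9 2-(5-bromo-2-{[3-methoxy-4-(methoxymethoxy)phenyl]methoxy}-3-(methoxymethoxy)phenyl)acetic acid
Conditions: NaBH4, NaOH, t-BuOH, 55 °C; then aq citric acid to pH 4, 0 °C
Reagents that add atoms: sodium hydroxide, [Na+].[OH-]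
Why: Jocic-Reeve reductive homologation, in which the alkoxide closes to a gem-dichloroepoxide, hydride opens it at the benzylic carbon and the resulting acyl chloride is hydrolysed to the arylacetate, all in a basic medium that spares the acetals, the benzyl ether and the aryl bromide.

Step 8
Reactants: 9 arylacetic acid
Product: 10 methyl 2-(5-bromo-2-{[3-methoxy-4-(methoxymethoxy)phenyl]methoxy}-3-(methoxymethoxy)phenyl)acetate
Conditions: MeI, K2CO3, DMF, rt
Reagents that add atoms: iodomethane, CI
Why: O-alkylation of the carboxylate gives the methyl ester without acid.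

Step 9
Reactants: 10 methyl arylacetate
Product: 11 methyl 2-diazo-2-(5-bromo-2-{[3-methoxy-4-(methoxymethoxy)phenyl]methoxy}-3-(methoxymethoxy)phenyl)acetate
Conditions: p-ABSA, DBU, MeCN, 0 °C → rt
Reagents that add atoms: 4-acetamidobenzenesulfonyl azide, CC(=O)Nc1ccc(cc1)S(=O)(=O)N=[N+]=[N-]
Why: Regitz diazo transfer to the aryl-activated ester α-carbon gives the donor/acceptor diazo compound.

Step 10
Reactants: 11 aryl diazoacetate
Product: 12 methyl (2R,3S)-5-bromo-2-[3-methoxy-4-(methoxymethoxy)phenyl]-7-(methoxymethoxy)-2,3-dihydro-1-benzofuran-3-carboxylate (cis)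
Conditions: Rh2(S-PTTL)4 (dirhodium tetrakis[N-phthaloyl-(S)-tert-leucinate], 1 mol %), toluene, −60 °C
Reagents that add atoms: none
Why: The dirhodium carbenoid inserts into the electron-rich benzylic C–H next to the ether oxygen (intramolecular 1,5 C–H insertion) and so forms C2–C3 and the five-membered ring; the chiral carboxylate ligands select one enantiotopic benzylic hydrogen, which should set C2 as R and give the cis ester.

Step 11
Reactants: 12 cis ester
Product: 13 methyl (2R,3R)-5-bromo-2-[3-methoxy-4-(methoxymethoxy)phenyl]-7-(methoxymethoxy)-2,3-dihydro-1-benzofuran-3-carboxylate (trans)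
Conditions: NaOMe (0.3 equiv), MeOH/THF, 0 °C → rt
Reagents that add atoms: none
Why: Enolate-mediated epimerisation of the ester α-centre C3 should lead to the thermodynamically favoured trans isomer, while the non-acidic C2 keeps its R configuration.

Step 12
Reactants: 13 trans ester
Product: 14 [(2R,3S)-5-bromo-2-[3-methoxy-4-(methoxymethoxy)phenyl]-7-(methoxymethoxy)-2,3-dihydro-1-benzofuran-3-yl]methanol
Conditions: LiBH4, THF, 0 °C → rt
Reagents that add atoms: none
Why: Hydride reduction of the methyl ester to the primary alcohol touches neither stereocentre, the aryl bromide nor the acetals (the descriptor at C3 changes from R to S only through the priority change).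

Step 13
Reactants: 14 primary alcohol
Product: 15 tert-butyl{[(2R,3S)-5-bromo-2-[3-methoxy-4-(methoxymethoxy)phenyl]-7-(methoxymethoxy)-2,3-dihydro-1-benzofuran-3-yl]methoxy}dimethylsilane
Conditions: TBSCl, imidazole, DMF, rt
Reagents that add atoms: tert-butyldimethylsilyl chloride, CC(C)(C)[Si](C)(C)Cl
Why: Silylation masks the primary alcohol, which would otherwise capture the aroylpalladium intermediate of the key step and consume base in the lithiation.

Step 14
Reactants: 15 silyl-protected aryl bromide
Product: 17 (2R,3S)-3-{[tert-butyl(dimethyl)silyl]oxymethyl}-5-ethynyl-2-[3-methoxy-4-(methoxymethoxy)phenyl]-7-(methoxymethoxy)-2,3-dihydro-1-benzofuran, via trimethylsilylalkyne 16 (not isolated)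
Conditions: Me3SiC≡CH, PdCl2(PhCN)2 (3 mol %), P(t-Bu)3·HBF4 (6 mol %), CuI (2 mol %), i-Pr2NH, dioxane, rt → 45 °C; filter; then K2CO3 (cat.), MeOH/THF, rt
Reagents that add atoms: ethynyltrimethylsilane, C#C[Si](C)(C)C
Why: Sonogashira coupling with a bulky electron-rich phosphine, which allows oxidative addition to the electron-rich aryl bromide, followed by base-catalysed methanolysis of the alkynyl C–Si bond, under which the alkyl silyl ether should survive.

Step 15
Reactants: 18 phloroglucinol
Product: 19 3,5-bis(methoxymethoxy)phenol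
Conditions: MOMCl (2.0 equiv), i-Pr2NEt, DMF, 0 °C → rt; chromatography
Reagents that add atoms: chloromethyl methyl ether, COCCl
Why: Statistical double O-alkylation of the symmetric triphenol can give only one bis-ether, which is separated from the mono- and tris-ethers.

Step 16
Reactants: 19 3,5-bis(methoxymethoxy)phenol
Product: 20 2-iodo-3,5-bis(methoxymethoxy)phenol
Conditions: I2, NaHCO3, THF/H2O, 0 °C
Reagents that add atoms: iodine, II
Why: Electrophilic iodination of the phenol under mildly basic, acetal-safe conditions should favour the two equivalent positions ortho to the free hydroxyl, statistically and sterically, over the position between the two MOM ethers, and the minor para isomer is removed by chromatography.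

Step 17
Reactants: 17 terminal alkyne; 20 2-iodo-3,5-bis(methoxymethoxy)phenol; 21 carbon monoxide
Product: 24 2-[(2R,3S)-3-{[tert-butyl(dimethyl)silyl]oxymethyl}-2-[3-methoxy-4-(methoxymethoxy)phenyl]-7-(methoxymethoxy)-2,3-dihydro-1-benzofuran-5-yl]-5,7-bis(methoxymethoxy)-4H-chromen-4-one, via ynone 22 (not isolated), via enaminone 23 (not isolated)
Conditions: PdCl2(PPh3)2 (5 mol %), CO (20 bar), Et2NH (solvent), 120 °C, autoclave
Reagents that add atoms: none
Why: Zerovalent palladium, formed in situ from PdCl2(PPh3)2, adds oxidatively to the C–I bond of 20, CO inserts to give the aroylpalladium species, and this couples with the amine-deprotonated terminal alkyne of 17 to form bonds C4a–C4 and C4–C3 in ynone 22. Diethylamine then adds in conjugate fashion to give enaminone 23, and the phenol oxygen closes ring C by addition–elimination at the β-carbon (6-endo closure, formally 6-endo-dig on the ynone), which forms O1–C2 and releases the amine. The closest known reaction type is the palladium-catalysed carbonylative annulation of 2-iodophenols with terminal arylacetylenes in a secondary amine to give flavones. No stereocentre is formed, and C2 and C3 of the dihydrobenzofuran are remote from the reacting sites and not acidic, so they should pass unchanged. The step needs carbonylative coupling to win over direct alkynylation (which would lead to a 2-arylbenzofuran) and over aminocarbonylation, which the CO pressure, the absence of copper and the ready CO insertion of the electron-rich, doubly ortho-substituted arylpalladium species should secure. It also needs 6-endo over 5-exo closure (aurone), which the enaminone pathway opened by the secondary amine should secure.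

Step 18
Reactants: 24 protected flavone
Product: 27 3-hydroxy-2-[(2R,3S)-3-{[tert-butyl(dimethyl)silyl]oxymethyl}-2-[3-methoxy-4-(methoxymethoxy)phenyl]-7-(methoxymethoxy)-2,3-dihydro-1-benzofuran-5-yl]-5,7-bis(methoxymethoxy)-4H-chromen-4-one, via 3-lithioflavone 25 (not isolated), via flavon-3-ylboronate 26 (not isolated)
Conditions: LiN(i-Pr)2 (1.3 equiv), THF, −78 °C; B(OMe)3, −78 → 0 °C; AcOH, 30% aq H2O2, 0 °C → rt
Reagents that add atoms: hydrogen peroxide, OO
Why: Chromone C3–H, next to the C4 carbonyl, is the only C–H acidic enough for the amide base, so vinylic lithiation, borylation and peroxide-induced 1,2-migration (boronate oxidation) should place the hydroxyl at C3 without touching the dihydrobenzofuran stereocentres.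

Step 19
Reactants: 27 protected flavonol
Product: 28 2,3-dehydrosilychristin
Conditions: HCl (1.25 M in MeOH), THF, 40 °C, under argon
Reagents that add atoms: none
Why: Acid-catalysed acetal exchange removes the four MOM groups and solvolysis removes the silyl ether; C3 is not epimerisable under acid, so even a reversible opening of the benzylic C2–O bond should reclose to the trans (2R,3S) isomer.

**Compound list**
1 | vanillin | COc1cc(C=O)ccc1O | starting material
2 | 3-methoxy-4-(methoxymethoxy)benzaldehyde | COCOc1ccc(C=O)cc1OC | intermediate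
3 | [3-methoxy-4-(methoxymethoxy)phenyl]methanol | COCOc1ccc(CO)cc1OC | intermediate
4 | 2,3-dihydroxybenzaldehyde | O=Cc1cccc(O)c1O | starting material
5 | 5-bromo-2,3-dihydroxybenzaldehyde | O=Cc1cc(Br)cc(O)c1O | intermediate
6 | 5-bromo-2-hydroxy-3-(methoxymethoxy)benzaldehyde | O=Cc1cc(Br)cc(OCOC)c1O | intermediate
7 | 5-bromo-2-{[3-methoxy-4-(methoxymethoxy)phenyl]methoxy}-3-(methoxymethoxy)benzaldehyde | O=Cc1cc(Br)cc(OCOC)c1OCc1ccc(OCOC)c(OC)c1 | intermediate
8 | racemic 1-(5-bromo-2-{[3-methoxy-4-(methoxymethoxy)phenyl]methoxy}-3-(methoxymethoxy)phenyl)-2,2,2-trichloroethanol | OC(c1cc(Br)cc(OCOC)c1OCc1ccc(OCOC)c(OC)c1)C(Cl)(Cl)Cl | intermediate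
9 | 2-(5-bromo-2-{[3-methoxy-4-(methoxymethoxy)phenyl]methoxy}-3-(methoxymethoxy)phenyl)acetic acid | OC(=O)Cc1cc(Br)cc(OCOC)c1OCc1ccc(OCOC)c(OC)c1 | intermediate
10 | methyl 2-(5-bromo-2-{[3-methoxy-4-(methoxymethoxy)phenyl]methoxy}-3-(methoxymethoxy)phenyl)acetate | COC(=O)Cc1cc(Br)cc(OCOC)c1OCc1ccc(OCOC)c(OC)c1 | intermediate
11 | methyl 2-diazo-2-(5-bromo-2-{[3-methoxy-4-(methoxymethoxy)phenyl]methoxy}-3-(methoxymethoxy)phenyl)acetate | COC(=O)C(=[N+]=[N-])c1cc(Br)cc(OCOC)c1OCc1ccc(OCOC)c(OC)c1 | intermediate
12 | methyl (2R,3S)-5-bromo-2-[3-methoxy-4-(methoxymethoxy)phenyl]-7-(methoxymethoxy)-2,3-dihydro-1-benzofuran-3-carboxylate (cis) | COc1cc([C@@H]2Oc3c(OCOC)cc(Br)cc3[C@@H]2C(=O)OC)ccc1OCOC | intermediate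
13 | methyl (2R,3R)-5-bromo-2-[3-methoxy-4-(methoxymethoxy)phenyl]-7-(methoxymethoxy)-2,3-dihydro-1-benzofuran-3-carboxylate (trans) | COc1cc([C@@H]2Oc3c(OCOC)cc(Br)cc3[C@H]2C(=O)OC)ccc1OCOC | intermediate
14 | [(2R,3S)-5-bromo-2-[3-methoxy-4-(methoxymethoxy)phenyl]-7-(methoxymethoxy)-2,3-dihydro-1-benzofuran-3-yl]methanol | COc1cc([C@@H]2Oc3c(OCOC)cc(Br)cc3[C@H]2CO)ccc1OCOC | intermediate
15 | tert-butyl{[(2R,3S)-5-bromo-2-[3-methoxy-4-(methoxymethoxy)phenyl]-7-(methoxymethoxy)-2,3-dihydro-1-benzofuran-3-yl]methoxy}dimethylsilane | COc1cc([C@@H]2Oc3c(OCOC)cc(Br)cc3[C@H]2CO[Si](C)(C)C(C)(C)C)ccc1OCOC | intermediate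
16 | (2R,3S)-3-{[tert-butyl(dimethyl)silyl]oxymethyl}-2-[3-methoxy-4-(methoxymethoxy)phenyl]-7-(methoxymethoxy)-5-[(trimethylsilyl)ethynyl]-2,3-dihydro-1-benzofuran | COc1cc([C@@H]2Oc3c(OCOC)cc(C#C[Si](C)(C)C)cc3[C@H]2CO[Si](C)(C)C(C)(C)C)ccc1OCOC | intermediate
17 | (2R,3S)-3-{[tert-butyl(dimethyl)silyl]oxymethyl}-5-ethynyl-2-[3-methoxy-4-(methoxymethoxy)phenyl]-7-(methoxymethoxy)-2,3-dihydro-1-benzofuran | COc1cc([C@@H]2Oc3c(OCOC)cc(C#C)cc3[C@H]2CO[Si](C)(C)C(C)(C)C)ccc1OCOC | intermediate
18 | phloroglucinol | Oc1cc(O)cc(O)c1 | starting material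
19 | 3,5-bis(methoxymethoxy)phenol | COCOc1cc(O)cc(OCOC)c1 | intermediate
20 | 2-iodo-3,5-bis(methoxymethoxy)phenol | COCOc1cc(O)c(I)c(OCOC)c1 | intermediate
21 | carbon monoxide | [C-]#[O+] | starting material
22 | 1-[2-hydroxy-4,6-bis(methoxymethoxy)phenyl]-3-[(2R,3S)-3-{[tert-butyl(dimethyl)silyl]oxymethyl}-2-[3-methoxy-4-(methoxymethoxy)phenyl]-7-(methoxymethoxy)-2,3-dihydro-1-benzofuran-5-yl]prop-2-yn-1-one | COc1cc([C@@H]2Oc3c(OCOC)cc(C#CC(=O)c4c(O)cc(OCOC)cc4OCOC)cc3[C@H]2CO[Si](C)(C)C(C)(C)C)ccc1OCOC | intermediate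
23 | 3-(diethylamino)-1-[2-hydroxy-4,6-bis(methoxymethoxy)phenyl]-3-[(2R,3S)-3-{[tert-butyl(dimethyl)silyl]oxymethyl}-2-[3-methoxy-4-(methoxymethoxy)phenyl]-7-(methoxymethoxy)-2,3-dihydro-1-benzofuran-5-yl]prop-2-en-1-one (alkene geometry not defined) | COc1cc([C@@H]2Oc3c(OCOC)cc(C(=CC(=O)c4c(O)cc(OCOC)cc4OCOC)N(CC)CC)cc3[C@H]2CO[Si](C)(C)C(C)(C)C)ccc1OCOC | intermediate
24 | 2-[(2R,3S)-3-{[tert-butyl(dimethyl)silyl]oxymethyl}-2-[3-methoxy-4-(methoxymethoxy)phenyl]-7-(methoxymethoxy)-2,3-dihydro-1-benzofuran-5-yl]-5,7-bis(methoxymethoxy)-4H-chromen-4-one | COc1cc([C@@H]2Oc3c(OCOC)cc(-c4oc5cc(OCOC)cc(OCOC)c5c(=O)c4)cc3[C@H]2CO[Si](C)(C)C(C)(C)C)ccc1OCOC | intermediate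
25 | 3-lithio derivative of 24 | COc1cc([C@@H]2Oc3c(OCOC)cc(-c4oc5cc(OCOC)cc(OCOC)c5c(=O)c4[Li])cc3[C@H]2CO[Si](C)(C)C(C)(C)C)ccc1OCOC | intermediate
26 | dimethyl boronate of 24 at chromone C3 | COc1cc([C@@H]2Oc3c(OCOC)cc(-c4oc5cc(OCOC)cc(OCOC)c5c(=O)c4B(OC)OC)cc3[C@H]2CO[Si](C)(C)C(C)(C)C)ccc1OCOC | intermediate
27 | 3-hydroxy-2-[(2R,3S)-3-{[tert-butyl(dimethyl)silyl]oxymethyl}-2-[3-methoxy-4-(methoxymethoxy)phenyl]-7-(methoxymethoxy)-2,3-dihydro-1-benzofuran-5-yl]-5,7-bis(methoxymethoxy)-4H-chromen-4-one | COc1cc([C@@H]2Oc3c(OCOC)cc(-c4oc5cc(OCOC)cc(OCOC)c5c(=O)c4O)cc3[C@H]2CO[Si](C)(C)C(C)(C)C)ccc1OCOC | intermediate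
28 | 2,3-dehydrosilychristin | COc1cc([C@@H]2Oc3c(O)cc(-c4oc5cc(O)cc(O)c5c(=O)c4O)cc3[C@H]2CO)ccc1O | target

**Totals**
Total step count: 19. Longest linear sequence: 15 steps (steps 3 to 14, then 17 to 19).

**Steps most likely to fail, with fallbacks**

Step 17 (carbonylative annulation). Oxidative addition to the hindered, electron-rich iodide may be slow, and direct alkynylation or capture of the aroylpalladium species by diethylamine may outrun carbonylative coupling. The fallback brings in the carbonyl carbon as an aldehyde instead of as CO; it sets out from 19 and 17 and comes back at ynone 22 and thus at 24. Phenol 19 is ortho-formylated (MgCl2, Et3N, paraformaldehyde, MeCN, reflux) to 2-hydroxy-4,6-bis(methoxymethoxy)benzaldehyde F1. Its sodium phenoxide (NaH, THF, 0 °C) is added to the lithium acetylide of 17 (n-BuLi, THF, −78 → 0 °C) to give the propargylic alcohol F2 as a mixture of carbinol epimers. MnO2 in CH2Cl2 oxidises it to ynone 22, and diethylamine in ethanol closes 22 to flavone 24 through the same enaminone 23.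

Step 10 (carbenoid C–H insertion). Facial selectivity may be eroded by the MOM ether ortho to the benzyloxy group, which would leave material of insufficient enantiomeric purity. The fallback replaces catalyst control by separation of covalent diastereomers; it sets out from alcohol 14 of insufficient purity and comes back at enantiopure 14. Alcohol 14 is esterified with (S)-2-methoxy-2-phenylacetic acid (DCC, DMAP, CH2Cl2) to the (S)-O-methylmandelate ester F3. The diastereomers are separated by chromatography or crystallisation, and K2CO3 in MeOH releases 14.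

Step 18 (C3 hydroxylation). The amide base may add to C2 of the chromone, or metalation may be incomplete. The fallback introduces the oxygen by electrophilic oxidation instead of metalation; it sets out from 24 and comes back at 27. Dimethyldioxirane (acetone/CH2Cl2, 0 °C) should epoxidise the C2–C3 double bond to the flavone 2,3-epoxide F4. A catalytic amount of p-toluenesulfonic acid in CH2Cl2 at 0 °C should then open the epoxide at C2 and tautomerise it to flavonol 27.

**Further compounds**
F1 | step 17 | 2-hydroxy-4,6-bis(methoxymethoxy)benzaldehyde | COCOc1cc(O)c(C=O)c(OCOC)c1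
F2 | step 17 | 1-[2-hydroxy-4,6-bis(methoxymethoxy)phenyl]-3-[(2R,3S)-3-{[tert-butyl(dimethyl)silyl]oxymethyl}-2-[3-methoxy-4-(methoxymethoxy)phenyl]-7-(methoxymethoxy)-2,3-dihydro-1-benzofuran-5-yl]prop-2-yn-1-ol (carbinol epimers) | COc1cc([C@@H]2Oc3c(OCOC)cc(C#CC(O)c4c(O)cc(OCOC)cc4OCOC)cc3[C@H]2CO[Si](C)(C)C(C)(C)C)ccc1OCOC
F3 | step 10 | [(2R,3S)-5-bromo-2-[3-methoxy-4-(methoxymethoxy)phenyl]-7-(methoxymethoxy)-2,3-dihydro-1-benzofuran-3-yl]methyl (S)-2-methoxy-2-phenylacetate | COc1cc([C@@H]2Oc3c(OCOC)cc(Br)cc3[C@H]2COC(=O)[C@@H](OC)c4ccccc4)ccc1OCOC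
F4 | step 18 | 2,3-epoxide of flavone 24 (epoxide configuration not defined) | COc1cc([C@@H]2Oc3c(OCOC)cc(C45OC4C(=O)c4c(OCOC)cc(OCOC)cc4O5)cc3[C@H]2CO[Si](C)(C)C(C)(C)C)ccc1OCOC
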